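**Retrosynthetic overview**
1. Target ⇐ tetraol 30 by acetylation of the three secondary alcohols; the ten-membered ring is opened at C9–C10 (intramolecular allylchromium addition to a C9 aldehyde) and is the last ring formed.
2. The γ-lactone ⇐ C7–C8 aldol of a dioxolanone enolate (C8, C9, C17–C19) with a (Z)-enal (C7), followed by lactonisation; it is the second ring formed.
3. Ring A with C1 and C14 ⇐ key step: desymmetrising boronate-tethered oxa-Michael addition of the C2 carbinol onto a Cs-symmetric 4,4-disubstituted cyclohexa-2,5-dienone.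
4. The dienone ⇐ benzoic acid by Birch reductive methylation (dearomatisation; ring A is formed first, from the arene), acylation with a (Z)-C3–C7 zinc reagent, CBS reduction and bis-allylic oxidation.
5. The C8/C17 unit ⇐ Evans syn-aldol of a propionyl oxazolidinone with ethyl glyoxylate.

Assumption: briarane numbering (C1–C20) is used for all intermediates, and 4-methyl-5,6-dihydro-2H-pyran-2-one and (R)-4-benzyl-3-propanoyl-1,3-oxazolidin-2-one are taken as purchasable.

**Route**

Step 1
Reactants: 1 benzoic acid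
Product: 3 1-methylcyclohexa-2,5-diene-1-carboxylic acid, via dilithium dienediolate 2 (not isolated)
Conditions: Li, NH3(l)/THF, −78 °C; MeI; aq. HCl
Reagents that add atoms: iodomethane, CI
Why: Birch reductive alkylation: the benzoate is reduced to the cross-conjugated dienediolate, which is C-methylated at the ipso carbon, so the arene becomes a Cs-symmetric 1,4-diene that already holds the C1 quaternary carbon (C15 methyl, C2 carboxyl) and no stereocentre yet.

Step 2
Reactants: 4 4-methyl-5,6-dihydro-2H-pyran-2-one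
Product: 5 (Z)-5-hydroxy-N-methoxy-N,3-dimethylpent-2-enamide
Conditions: MeNH(OMe)·HCl, i-PrMgCl, THF, −20 → 0 °C; aq. NH4Cl
Reagents that add atoms: N,O-dimethylhydroxylamine hydrochloride, CNOC.Cl
Why: Weinreb aminolysis of the δ-lactone by the magnesium amide (acyl substitution), with the Z geometry of the future C5=C6 bond inherited from the six-membered ring.

Step 3
Reactants: 5 (Z)-5-hydroxy-N-methoxy-N,3-dimethylpent-2-enamide
Product: 6 (Z)-5-iodo-N-methoxy-N,3-dimethylpent-2-enamide
Conditions: I2, PPh3, imidazole, CH2Cl2, 0 °C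
Reagents that add atoms: iodine, II
Why: Appel iodination of the primary alcohol (SN2 on the alkoxyphosphonium ion) leaves the enamide and its geometry untouched.

Step 4
Reactants: 3 1-methylcyclohexa-2,5-diene-1-carboxylic acid; 6 (Z)-5-iodo-N-methoxy-N,3-dimethylpent-2-enamide
Product: 9 (Z)-N-methoxy-N,3-dimethyl-6-(1-methylcyclohexa-2,5-dien-1-yl)-6-oxohex-2-enamide, via acyl chloride 7 (not isolated), via alkylzinc iodide 8 (not isolated)
Conditions: 3, (COCl)2, DMF (cat.), CH2Cl2, then evaporate; 6, Zn dust, THF, 35 °C; combine, Pd(PPh3)4 (5 mol %), THF, 0 → 23 °C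
Reagents that add atoms: none
Why: Negishi acylation of the acid chloride with the functionalised alkylzinc iodide stops at the ketone, the quaternary α-carbon excludes ketene formation, and no stereocentre is involved.

Step 5
Reactants: 9 (Z)-N-methoxy-N,3-dimethyl-6-(1-methylcyclohexa-2,5-dien-1-yl)-6-oxohex-2-enamide
Product: 10 (2Z,6R)-6-hydroxy-N-methoxy-N,3-dimethyl-6-(1-methylcyclohexa-2,5-dien-1-yl)hex-2-enamide
Conditions: (S)-2-methyl-CBS-oxazaborolidine [(S)-1-methyl-3,3-diphenyltetrahydro-1H,3H-pyrrolo[1,2-c][1,3,2]oxazaborole] (20 mol %), catecholborane, toluene, −78 °C; MeOH, aq. NaOH wash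
Reagents that add atoms: none
Why: Corey–Bakshi–Shibata reduction in which the quaternary dienyl carbon is the large and the CH2 chain the small substituent, so the (S)-catalyst gives the (R)-carbinol at C2, while catecholborane at −78 °C spares the olefins and the Weinreb amide.

Step 6
Reactants: 10 (2Z,6R)-6-hydroxy-N-methoxy-N,3-dimethyl-6-(1-methylcyclohexa-2,5-dien-1-yl)hex-2-enamide
Product: 11 (2Z,6R)-6-hydroxy-N-methoxy-N,3-dimethyl-6-(1-methyl-4-oxocyclohexa-2,5-dien-1-yl)hex-2-enamide
Conditions: Rh2(cap)4 (dirhodium tetracaprolactamate, 1 mol %), t-BuOOH (70% aq.), NaHCO3, CH2Cl2, 23 °C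
Reagents that add atoms: tert-butyl hydroperoxide, CC(C)(C)OO
Why: Dirhodium-catalysed allylic oxidation by tert-butylperoxyl radicals attacks the doubly allylic CH2 (weakest C–H bond, much weaker than the carbinol C–H) and gives the symmetric cyclohexa-2,5-dienone, the buffered medium avoiding alkoxide formation and retro-aldol aromatisation.

Step 7
Reactants: 11 (2Z,6R)-6-hydroxy-N-methoxy-N,3-dimethyl-6-(1-methyl-4-oxocyclohexa-2,5-dien-1-yl)hex-2-enamide
Product: 13 (2Z,6R)-6-hydroxy-6-[(1S,6S)-6-hydroxy-1-methyl-4-oxocyclohex-2-en-1-yl]-N-methoxy-N,3-dimethylhex-2-enamide, via cyclic phenylboronate 12 (not isolated)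
Conditions: PhB(OH)2, quinuclidine (20 mol %), 4 Å molecular sieves, CH2Cl2, 23 °C; then pinacol
Reagents that add atoms: phenylboronic acid, OB(O)c1ccccc1
Why: Proposed new method: the C2 hydroxyl forms a boronic hemiester whose amine-activated B–OH oxygen adds to one of the two diastereotopic enone β-carbons through a six-membered chair with the C3 chain and the C14–C13 ring bond equatorial (the other arm needs an axial substituent), so O14 arrives cis to C2 and the prochiral C1 becomes S with C14 S; the closest known reaction type is the amine-promoted boronic acid oxa-Michael addition to δ-hydroxy enones, here used for diastereotopic-group selection on a cyclohexadienone.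

Step 8
Reactants: 13 (2Z,6R)-6-hydroxy-6-[(1S,6S)-6-hydroxy-1-methyl-4-oxocyclohex-2-en-1-yl]-N-methoxy-N,3-dimethylhex-2-enamide
Product: 14 (2Z,6R)-N-methoxy-N,3-dimethyl-6-[(1S,6S)-1-methyl-4-oxo-6-(triethylsilyloxy)cyclohex-2-en-1-yl]-6-(triethylsilyloxy)hex-2-enamide
Conditions: Et3SiOTf, 2,6-lutidine, CH2Cl2, −78 °C
Reagents that add atoms: triethylsilyl trifluoromethanesulfonate, CC[Si](CC)(CC)OS(=O)(=O)C(F)(F)F
Why: Silyl triflate/lutidine protection of both secondary alcohols proceeds cold without β-elimination and, unlike a cyclic acetal, leaves ring A conformationally free for the later ring closure.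

Step 9
Reactants: 14 (bis-silyl ether enone)
Product: 15 (2Z,6R)-6-[(1S,6S)-3-iodo-1-methyl-4-oxo-6-(triethylsilyloxy)cyclohex-2-en-1-yl]-N-methoxy-N,3-dimethyl-6-(triethylsilyloxy)hex-2-enamide
Conditions: I2, pyridine/CH2Cl2, 0 → 23 °C
Reagents that add atoms: iodine, II
Why: Pyridine-mediated α-iodination of the enone (conjugate addition of pyridine, iodination of the enolate, elimination) is specific for the unsubstituted enone α-carbon C11.

Step 10
Reactants: 15 (α-iodoenone)
Product: 16 (2Z,6R)-6-[(1S,6S)-1,3-dimethyl-4-oxo-6-(triethylsilyloxy)cyclohex-2-en-1-yl]-N-methoxy-N,3-dimethyl-6-(triethylsilyloxy)hex-2-enamide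
Conditions: Me2Zn, Pd(dppf)Cl2 (5 mol %), THF, 0 → 23 °C
Reagents that add atoms: dimethylzinc, C[Zn]C
Why: Negishi cross-coupling of the α-iodoenone installs the C20 methyl on C11 under neutral conditions that do not eliminate the β-silyloxy group.

Step 11
Reactants: 16 (α-methyl enone Weinreb amide)
Product: 17 (2Z,6R)-6-[(1S,6S)-4-hydroxy-1,3-dimethyl-6-(triethylsilyloxy)cyclohex-2-en-1-yl]-3-methyl-6-(triethylsilyloxy)hex-2-enal (both C12 epimers)
Conditions: i-Bu2AlH (excess), CH2Cl2, −78 °C; aq. potassium sodium tartrate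
Reagents that add atoms: none
Why: i-Bu2AlH reduces the Weinreb amide to the aldehyde through its stable aluminium chelate (released only on work-up, so the Z-enal is neither over-reduced nor isomerised) and the enone by 1,2-addition to the allylic alcohol, whose C12 epimer mixture is irrelevant because this centre becomes sp2 in step 19.

Step 12
Reactants: 17 (enal allylic alcohol)
Product: 18 C12 diethyl phosphate of 17
Conditions: ClP(O)(OEt)2, pyridine, 4-(dimethylamino)pyridine (cat.), CH2Cl2, 0 °C
Reagents that add atoms: diethyl chlorophosphate, CCOP(=O)(Cl)OCC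
Why: Phosphorylation of the only free hydroxyl turns C12–O into the leaving group needed for allylchromium formation, and the enal is inert to it.

Step 13
Reactants: 19 (R)-4-benzyl-3-propanoyl-1,3-oxazolidin-2-one; 20 ethyl glyoxylate
Product: 21 ethyl (2R,3R)-4-[(4R)-4-benzyl-2-oxo-1,3-oxazolidin-3-yl]-2-hydroxy-3-methyl-4-oxobutanoate
Conditions: n-Bu2BOTf, i-Pr2NEt, CH2Cl2, 0 °C; 20, −78 → 0 °C; pH 7 buffer, MeOH, H2O2
Reagents that add atoms: none
Why: Evans syn-aldol reaction: the Z-boron enolate adds to the glyoxylate through a chair Zimmerman–Traxler transition state on the face away from the benzyl group, which sets the future C8 carbinol (R) and C17 methyl centre (R) syn to each other.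

Step 14
Reactants: 21 (Evans aldol adduct)
Product: 22 (2R,3R)-2-hydroxy-3-methylbutanedioic acid
Conditions: LiOH, H2O2, THF/H2O, 0 → 23 °C; Na2SO3; HCl to pH 1
Reagents that add atoms: lithium hydroxide, [Li+].[OH-]; hydrogen peroxide, OO
Why: Lithium hydroperoxide cleaves the imide at the exocyclic carbonyl and hydroxide saponifies the ethyl ester at a temperature where the C17 α-stereocentre does not epimerise.

Step 15
Reactants: 22 (2R,3R)-2-hydroxy-3-methylbutanedioic acid
Product: 23 (2R)-2-[(2R,4R)-2-tert-butyl-5-oxo-1,3-dioxolan-4-yl]propanoic acid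
Conditions: t-BuCHO, p-TsOH (cat.), H2SO4 (cat.), pentane, reflux, Dean–Stark
Reagents that add atoms: pivalaldehyde, CC(C)(C)C=O
Why: Acid-catalysed acetalisation of the α-hydroxy acid unit (five-membered dioxolanone preferred, as with malic acid) gives under thermodynamic control the cis-dioxolanone, whose acetal centre stores the C8 configuration (self-regeneration of stereocentres).

Step 16
Reactants: 18 C12 diethyl phosphate of 17; 23 (2R)-2-[(2R,4R)-2-tert-butyl-5-oxo-1,3-dioxolan-4-yl]propanoic acid
Product: 26 spiro dioxolanone γ-lactone, via dilithium enolate 24 (not isolated), via aldol hydroxy acid 25 (not isolated)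
Conditions: 23, LiN(SiMe3)2 (2.1 equiv), THF, −78 °C; 18, −78 °C; AcOH, −78 → 23 °C
Reagents that add atoms: none
Why: Seebach aldol reaction: the dioxolanone enolate is attacked anti to the tert-butyl group (retention at C8) through a chair Zimmerman–Traxler transition state with the enolate oxygen cis to the C17 branch, which places O7 anti to O8 and syn to C17 (C7 S), and the γ-hydroxy acid then lactonises to close the lactone ring.

Step 17
Reactants: 26 (spiro dioxolanone γ-lactone)
Product: 27 8-hydroxy-8-(hydroxymethyl) γ-lactone (C9 as CH2OH)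
Conditions: NaBH4, EtOH/THF, 0 °C; aq. NH4Cl
Reagents that add atoms: none
Why: Chemoselective borohydride reduction of the activated acetal-ester carbonyl: the hemiacetal collapses with loss of pivalaldehyde and the freed C9 aldehyde is reduced on to the primary alcohol, while the α-branched γ-lactone and the phosphate survive at 0 °C.

Step 18
Reactants: 27 (diol)
Product: 28 8-formyl-8-hydroxy γ-lactone (C9 aldehyde) with the C12 allylic phosphate
Conditions: SO3·pyridine, DMSO, i-Pr2NEt, CH2Cl2, 0 °C
Reagents that add atoms: none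
Why: Parikh–Doering oxidation converts the primary alcohol into a non-enolisable α-hydroxy aldehyde without glycol cleavage, and the tertiary C8 hydroxyl cannot be oxidised.

Step 19
Reactants: 28 (aldehyde allylic phosphate)
Product: 29 2,14-bis(triethylsilyl) ether of the 2,9,14-tri-O-deacetyl derivative of the target
Conditions: CrCl2 (8 equiv), LiI (cat.), DMF/THF, 23 °C, 2 mM, slow addition
Reagents that add atoms: none
Why: Nozaki–Hiyama–Kishi-type allylation: two equivalents of divalent chromium reduce the allylic phosphate (through the iodide) to an allylchromium species that attacks the C9 aldehyde with its γ-carbon C10 in a closed six-membered transition state, which forms the ten-membered ring and the C11=C12 olefin; the arrangement with the C14 silyloxy group equatorial and the C2 branch pseudo-axial lets C9 bond anti to C2 (trans fusion, C10 S), and chelation of the C8 hydroxyl to chromium with delivery from the C7 side of the tether should give the 9R carbinol.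

Step 20
Reactants: 29 (bis-silyl ether macrocycle)
Product: 30 2,9,14-tri-O-deacetyl derivative of the target
Conditions: HF·pyridine, THF/pyridine, 0 → 23 °C
Reagents that add atoms: none
Why: Fluoride-mediated cleavage of both triethylsilyl ethers under buffered conditions leaves the β-hydroxy lactone intact (no retro-aldol, no lactone migration).

Step 21
Reactants: 30 2,9,14-tri-O-deacetyl derivative of the target
Product: 31 target
Conditions: Ac2O, pyridine, 4-(dimethylamino)pyridine (cat.), CH2Cl2, 0 → 23 °C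
Reagents that add atoms: acetic anhydride, CC(=O)OC(C)=O
Why: Nucleophile-catalysed acylation esterifies the three secondary alcohols (C2, C9, C14) while the hindered tertiary C8 hydroxyl stays free, which gives the target.

**Compound list**

1 | benzoic acid | OC(=O)c1ccccc1 | starting material
2 | dilithium (cyclohexa-2,5-dien-1-ylidene)methanediolate | [Li+].[Li+].[O-]C([O-])=C1C=CCC=C1 | intermediate
3 | 1-methylcyclohexa-2,5-diene-1-carboxylic acid | CC1(C=CCC=C1)C(=O)O | intermediate
4 | 4-methyl-5,6-dihydro-2H-pyran-2-one | CC1=CC(=O)OCC1 | starting material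
5 | (Z)-5-hydroxy-N-methoxy-N,3-dimethylpent-2-enamide | CON(C)C(=O)/C=C(/C)CCO | intermediate
6 | (Z)-5-iodo-N-methoxy-N,3-dimethylpent-2-enamide | CON(C)C(=O)/C=C(/C)CCI | intermediate
7 | 1-methylcyclohexa-2,5-diene-1-carbonyl chloride | CC1(C=CCC=C1)C(Cl)=O | intermediate
8 | [(Z)-5-[methoxy(methyl)amino]-3-methyl-5-oxopent-3-en-1-yl]zinc iodide | CON(C)C(=O)/C=C(/C)CC[Zn]I | intermediate
9 | (Z)-N-methoxy-N,3-dimethyl-6-(1-methylcyclohexa-2,5-dien-1-yl)-6-oxohex-2-enamide | CON(C)C(=O)/C=C(/C)CCC(=O)C1(C)C=CCC=C1 | intermediate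
10 | (2Z,6R)-6-hydroxy-N-methoxy-N,3-dimethyl-6-(1-methylcyclohexa-2,5-dien-1-yl)hex-2-enamide | CON(C)C(=O)/C=C(/C)CC[C@@H](O)C1(C)C=CCC=C1 | intermediate
11 | (2Z,6R)-6-hydroxy-N-methoxy-N,3-dimethyl-6-(1-methyl-4-oxocyclohexa-2,5-dien-1-yl)hex-2-enamide | CON(C)C(=O)/C=C(/C)CC[C@@H](O)C1(C)C=CC(=O)C=C1 | intermediate
12 | cyclic phenylboronate of 13 (boron bridges O2 and O14 in a 1,3,2-dioxaborinane cis-fused to ring A) | c1ccccc1B2O[C@H]3CC(=O)C=C[C@@]3(C)[C@H](O2)CC/C(C)=C\C(=O)N(C)OC | intermediate
13 | (2Z,6R)-6-hydroxy-6-[(1S,6S)-6-hydroxy-1-methyl-4-oxocyclohex-2-en-1-yl]-N-methoxy-N,3-dimethylhex-2-enamide (C1 S, C2 R, C14 S) | O[C@H]1CC(=O)C=C[C@@]1(C)[C@H](O)CC/C(C)=C\C(=O)N(C)OC | intermediate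
14 | (2Z,6R)-N-methoxy-N,3-dimethyl-6-[(1S,6S)-1-methyl-4-oxo-6-(triethylsilyloxy)cyclohex-2-en-1-yl]-6-(triethylsilyloxy)hex-2-enamide | CC[Si](CC)(CC)O[C@H]1CC(=O)C=C[C@@]1(C)[C@H](O[Si](CC)(CC)CC)CC/C(C)=C\C(=O)N(C)OC | intermediate
15 | (2Z,6R)-6-[(1S,6S)-3-iodo-1-methyl-4-oxo-6-(triethylsilyloxy)cyclohex-2-en-1-yl]-N-methoxy-N,3-dimethyl-6-(triethylsilyloxy)hex-2-enamide | CC[Si](CC)(CC)O[C@H]1CC(=O)C(I)=C[C@@]1(C)[C@H](O[Si](CC)(CC)CC)CC/C(C)=C\C(=O)N(C)OC | intermediate
16 | (2Z,6R)-6-[(1S,6S)-1,3-dimethyl-4-oxo-6-(triethylsilyloxy)cyclohex-2-en-1-yl]-N-methoxy-N,3-dimethyl-6-(triethylsilyloxy)hex-2-enamide | CC[Si](CC)(CC)O[C@H]1CC(=O)C(C)=C[C@@]1(C)[C@H](O[Si](CC)(CC)CC)CC/C(C)=C\C(=O)N(C)OC | intermediate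
17 | (2Z,6R)-6-[(1S,6S)-4-hydroxy-1,3-dimethyl-6-(triethylsilyloxy)cyclohex-2-en-1-yl]-3-methyl-6-(triethylsilyloxy)hex-2-enal (both C12 epimers) | CC[Si](CC)(CC)O[C@H]1CC(O)C(C)=C[C@@]1(C)[C@H](O[Si](CC)(CC)CC)CC/C(C)=C\C=O | intermediate
18 | C12 diethyl phosphate of 17 (both C12 epimers) | CC[Si](CC)(CC)O[C@H]1CC(OP(=O)(OCC)OCC)C(C)=C[C@@]1(C)[C@H](O[Si](CC)(CC)CC)CC/C(C)=C\C=O | intermediate
19 | (R)-4-benzyl-3-propanoyl-1,3-oxazolidin-2-one | CCC(=O)N1[C@H](Cc2ccccc2)COC1=O | starting material
20 | ethyl glyoxylate | CCOC(=O)C=O | starting material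
21 | ethyl (2R,3R)-4-[(4R)-4-benzyl-2-oxo-1,3-oxazolidin-3-yl]-2-hydroxy-3-methyl-4-oxobutanoate | CCOC(=O)[C@H](O)[C@@H](C)C(=O)N1[C@H](Cc2ccccc2)COC1=O | intermediate
22 | (2R,3R)-2-hydroxy-3-methylbutanedioic acid | OC(=O)[C@H](O)[C@@H](C)C(=O)O | intermediate
23 | (2R)-2-[(2R,4R)-2-tert-butyl-5-oxo-1,3-dioxolan-4-yl]propanoic acid (cis-dioxolanone) | OC(=O)[C@H](C)[C@H]1O[C@@H](C(C)(C)C)OC1=O | intermediate
24 | dilithium salt of 23 (carboxylate plus dioxolanone enolate) | [Li+].[Li+].[O-]C(=O)[C@H](C)C1=C([O-])O[C@H](C(C)(C)C)O1 | intermediate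
25 | aldol hydroxy acid (C7 carbinol S, C8 quaternary in the dioxolanone, C17 bearing CH3 and CO2H) | CC[Si](CC)(CC)O[C@H]1CC(OP(=O)(OCC)OCC)C(C)=C[C@@]1(C)[C@H](O[Si](CC)(CC)CC)CC/C(C)=C\[C@H](O)[C@@]2(O[C@@H](C(C)(C)C)OC2=O)[C@@H](C)C(=O)O | intermediate
26 | spiro dioxolanone γ-lactone (lactone C7–O–C19, spiro centre C8) | CC[Si](CC)(CC)O[C@H]1CC(OP(=O)(OCC)OCC)C(C)=C[C@@]1(C)[C@H](O[Si](CC)(CC)CC)CC/C(C)=C\[C@@H]2OC(=O)[C@H](C)[C@]23O[C@@H](C(C)(C)C)OC3=O | intermediate
27 | 8-hydroxy-8-(hydroxymethyl) γ-lactone (C9 as CH2OH; C7, C8, C17 as in 26) | CC[Si](CC)(CC)O[C@H]1CC(OP(=O)(OCC)OCC)C(C)=C[C@@]1(C)[C@H](O[Si](CC)(CC)CC)CC/C(C)=C\[C@@H]2OC(=O)[C@H](C)[C@@]2(O)CO | intermediate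
28 | 8-formyl-8-hydroxy γ-lactone (C9 aldehyde) with the C12 allylic phosphate | CC[Si](CC)(CC)O[C@H]1CC(OP(=O)(OCC)OCC)C(C)=C[C@@]1(C)[C@H](O[Si](CC)(CC)CC)CC/C(C)=C\[C@@H]2OC(=O)[C@H](C)[C@@]2(O)C=O | intermediate
29 | 2,14-bis(triethylsilyl) ether of the 2,9,14-tri-O-deacetyl derivative of the target | CC[Si](CC)(CC)O[C@H]1CC=C(C)[C@@H]2[C@@H](O)[C@@]3(O)[C@H](/C=C(/C)CC[C@@H](O[Si](CC)(CC)CC)[C@@]12C)OC(=O)[C@@H]3C | intermediate
30 | 2,9,14-tri-O-deacetyl derivative of the target | O[C@H]1CC=C(C)[C@@H]2[C@@H](O)[C@@]3(O)[C@H](/C=C(/C)CC[C@@H](O)[C@@]12C)OC(=O)[C@@H]3C | intermediate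
31 | target | CC(=O)O[C@H]1CC=C(C)[C@@H]2[C@@H](OC(C)=O)[C@@]3(O)[C@H](/C=C(/C)CC[C@@H](OC(C)=O)[C@@]12C)OC(=O)[C@@H]3C | target

**Step count and risks**

Total: 21 steps. Longest linear sequence: 17 steps (2, 3, 4–12, 16–21, from 4-methyl-5,6-dihydro-2H-pyran-2-one); from benzoic acid it is 16.

The three steps most likely to fail:

Step 7 (desymmetrising oxa-Michael addition). The arm selectivity rests on a chair argument only, and the hydroxy dienone 11 can undergo retro-aldol aromatisation under base. The fallback sets out from 10 and never makes a hydroxy dienone. Hydroxyl-directed epoxidation of the diene with VO(acac)2 and t-BuOOH (CH2Cl2, 0 °C) selects one of the two diastereotopic ring olefins on the face cis to C2 and gives the epoxy alcohol F1. Rh2(cap)4/t-BuOOH oxidation of the only remaining allylic CH2 then gives the epoxy enone F2. Reductive opening of the α,β-epoxy ketone with SmI2 (THF/MeOH, −78 °C) cleaves the C13–O bond and gives the β-hydroxy ketone 13, where the route is rejoined.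

Step 16 (aldol addition and lactonisation). The C8 configuration is secure, but the C7 carbinol selectivity of dioxolanone enolate aldols can be modest. The fallback sets out from 18 and 23. If the C7 epimer predominates, the aldol is quenched cold with aqueous NH4Cl so that the epimeric hydroxy acid F3 is isolated without lactonisation. Mitsunobu lactonisation (PPh3, DIAD, THF, 0 °C) then closes the γ-lactone with inversion at the allylic carbon C7. C7 is thus set by SN2 displacement instead of by the aldol face, and the route is rejoined at 26.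

Step 19 (chromium-mediated macrocyclisation). The risks are oligomerisation, the wrong face at C10 or C9 (a closed transition state with a ring-constrained allyl unit normally favours the other C9/C10 relationship, so the outcome here depends on chelation and the tether), and lactone migration to the C9 alkoxide. The fallback sets out from 27 and uses an open transition state instead. Palladium-catalysed stannylation of the allylic phosphate (Pd(PPh3)4, (Bu3Sn)2, LiCl, THF) gives the allylstannane diol F4. Parikh–Doering oxidation gives the allylstannane aldehyde F5. BF3·OEt2 at −78 °C under high dilution then closes the ring by an allylstannane–aldehyde addition through an acyclic, antiperiplanar transition state, and the route is rejoined at 29.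

**Further compounds**

F1 | step 7 | (2Z,6R)-6-hydroxy-N-methoxy-N,3-dimethyl-6-(epoxycyclohexenyl)hex-2-enamide: 10 with a C13–C14 epoxide cis to C2 | [C@H]12O[C@H]1CC=C[C@@]2(C)[C@H](O)CC/C(C)=C\C(=O)N(C)OC
F2 | step 7 | epoxy enone: F1 with C12 oxidised to the ketone | [C@H]12O[C@H]1C(=O)C=C[C@@]2(C)[C@H](O)CC/C(C)=C\C(=O)N(C)OC
F3 | step 16 | C7 epimer of the aldol hydroxy acid 25 | CC[Si](CC)(CC)O[C@H]1CC(OP(=O)(OCC)OCC)C(C)=C[C@@]1(C)[C@H](O[Si](CC)(CC)CC)CC/C(C)=C\[C@@H](O)[C@@]2(O[C@@H](C(C)(C)C)OC2=O)[C@@H](C)C(=O)O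
F4 | step 19 | allylstannane diol: 27 with tributylstannyl at C12 in place of the phosphate | CC[Si](CC)(CC)O[C@H]1CC([Sn](CCCC)(CCCC)CCCC)C(C)=C[C@@]1(C)[C@H](O[Si](CC)(CC)CC)CC/C(C)=C\[C@@H]2OC(=O)[C@H](C)[C@@]2(O)CO
F5 | step 19 | allylstannane aldehyde: F4 with C9 oxidised to the aldehyde | CC[Si](CC)(CC)O[C@H]1CC([Sn](CCCC)(CCCC)CCCC)C(C)=C[C@@]1(C)[C@H](O[Si](CC)(CC)CC)CC/C(C)=C\[C@@H]2OC(=O)[C@H](C)[C@@]2(O)C=O
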